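**Plan**

- Retrosynthesis: the pyranone (ring C) is cut to a silyl enol ether plus malonyl dichloride; the cyclohexanone (ring B) is cut at the C3–C4 bond to an open (E)-β-alkoxyvinyl o-tolyl ketone; that enone is cut at C3–O (chiral alcohol) and C1–C2 (ethynyl Grignard reagent plus aldehyde); the acetyl and 3-methylbutyl groups on the benzene ring (ring A) are cut by cross-coupling back to 2,4-dihydroxy-6-methylbenzaldehyde.
- Forward: ring A is bought and decorated (triflate to 3-methylbutyl, bromide to acetyl to silyl enol ether), the enone chain is attached, ring B is closed, ring C is built last, and one acid step frees the three hydroxyl groups.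
- Enabling feature: the C1 ketone sits on C8a next to C4a, which carries C4, so the open precursor is an o-methylaryl ketone. Light turns it into a dienol in which C4=C4a–C8a=C1–C2=C3 is a hexatriene made of exactly the six carbons of ring B; its 6π closure forms C4–C3 and leaves the ketone at C1 and the oxygen at C3.
- Stereochemistry: the only stereocenter, C3, is set in that ring closure under control of 1-(2,4,6-triisopropylphenyl)ethanol carried on the enol ether oxygen; the two C3 epimers are diastereomers, and the auxiliary ether doubles as the 3-OH protecting group until the last step.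

Key step: step 10

Abbreviations: MOM = methoxymethyl; TBS = tert-butyldimethylsilyl; Trip = 2,4,6-triisopropylphenyl. Tetralone numbering (C1 ketone to C8a) is used throughout.

Assumption (chemistry): the auxiliary is taken to shield one face of C2=C3 as enol ethers of this alcohol do in known cycloadditions (O–C3 bond s-cis, carbinol C–H in the enone plane). The enantiomer of the alcohol that gives (3R) is meant; both are purchasable.

**Step 1**
Reactants: 1 2,4-dihydroxy-6-methylbenzaldehyde
Product: 2 4-formyl-3-hydroxy-5-methylphenyl trifluoromethanesulfonate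
Conditions: Tf2O (1.05 equiv), pyridine, CH2Cl2, −20 to 0 °C
Reagents that add atoms: trifluoromethanesulfonic anhydride, O=S(=O)(OS(=O)(=O)C(F)(F)F)C(F)(F)F
Why: Phenol O-sulfonylation should take the 4-hydroxyl only, because the 2-hydroxyl is tied up in a hydrogen bond to the aldehyde and is the less acidic one.

**Step 2**
Reactants: 2 4-formyl-3-hydroxy-5-methylphenyl trifluoromethanesulfonate
Product: 3 4-formyl-3-(methoxymethoxy)-5-methylphenyl trifluoromethanesulfonate
Conditions: MOMCl, iPr2NEt, CH2Cl2, 0 °C to rt
Reagents that add atoms: chloromethyl methyl ether, COCCl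
Why: O-alkylation of the remaining phenol (MOM ether formation) removes the acidic OH that would consume organometallic reagents and quench the excited ketone later.

**Step 3**
Reactants: 3 4-formyl-3-(methoxymethoxy)-5-methylphenyl trifluoromethanesulfonate; 4 (3-methylbutyl)zinc bromide
Product: 5 2-(methoxymethoxy)-6-methyl-4-(3-methylbutyl)benzaldehyde
Conditions: Pd(dppf)Cl2 (3 mol%), THF, 50 °C
Reagents that add atoms: none
Why: Negishi sp2–sp3 cross-coupling of the unhindered aryl triflate with a primary alkylzinc halide, a reagent that does not add to the aldehyde.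

**Step 4**
Reactants: 5 2-(methoxymethoxy)-6-methyl-4-(3-methylbutyl)benzaldehyde
Product: 6 3-bromo-6-(methoxymethoxy)-2-methyl-4-(3-methylbutyl)benzaldehyde
Conditions: NBS, DMF, 0 °C to rt, dark
Reagents that add atoms: N-bromosuccinimide, O=C1CCC(=O)N1Br
Why: Electrophilic aromatic bromination should go para to the MOM ether oxygen (the position between the methyl and 3-methylbutyl groups, meta to the aldehyde), and polar radical-free conditions spare the benzylic hydrogens.

**Step 5**
Reactants: 6 3-bromo-6-(methoxymethoxy)-2-methyl-4-(3-methylbutyl)benzaldehyde; 7 tributyl(1-ethoxyvinyl)stannane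
Product: 9 3-acetyl-6-(methoxymethoxy)-2-methyl-4-(3-methylbutyl)benzaldehyde, via enol ether 8 (not isolated)
Conditions: Pd(PtBu3)2 (5 mol%), CsF, dioxane, 90 °C; then 1 M HCl, THF, 0 °C
Reagents that add atoms: water, O
Why: Fluoride-promoted Stille coupling with a bulky phosphine suits the doubly ortho-substituted bromide and brings in a masked acetyl group, and dilute acid hydrolyses the enol ether much faster than the aryl MOM ether.

**Step 6**
Reactants: 9 3-acetyl-6-(methoxymethoxy)-2-methyl-4-(3-methylbutyl)benzaldehyde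
Product: 10 3-[1-(tert-butyldimethylsilyloxy)vinyl]-6-(methoxymethoxy)-2-methyl-4-(3-methylbutyl)benzaldehyde
Conditions: TBSOTf, Et3N (excess), CH2Cl2, −78 to 0 °C
Reagents that add atoms: tert-butyldimethylsilyl trifluoromethanesulfonate, CC(C)(C)[Si](C)(C)OS(=O)(=O)C(F)(F)F
Why: Soft enolization/O-silylation of the only enolizable carbonyl gives the silyl enol ether, which hides this ketone from the Grignard reagent and from light and later serves as the nucleophile for ring C.

**Step 7**
Reactants: 10 3-[1-(tert-butyldimethylsilyloxy)vinyl]-6-(methoxymethoxy)-2-methyl-4-(3-methylbutyl)benzaldehyde; 11 ethynylmagnesium bromide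
Product: 12 racemic 1-{3-[1-(tert-butyldimethylsilyloxy)vinyl]-6-(methoxymethoxy)-2-methyl-4-(3-methylbutyl)phenyl}prop-2-yn-1-ol
Conditions: THF, −78 to 0 °C; then aq NH4Cl
Reagents that add atoms: none
Why: Grignard 1,2-addition to the aldehyde forms the C1–C2 bond; the carbinol centre is destroyed in the next step, so it needs no control.

**Step 8**
Reactants: 12 racemic 1-{3-[1-(tert-butyldimethylsilyloxy)vinyl]-6-(methoxymethoxy)-2-methyl-4-(3-methylbutyl)phenyl}prop-2-yn-1-ol
Product: 13 1-{3-[1-(tert-butyldimethylsilyloxy)vinyl]-6-(methoxymethoxy)-2-methyl-4-(3-methylbutyl)phenyl}prop-2-yn-1-one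
Conditions: MnO2 (excess), CH2Cl2, rt
Reagents that add atoms: none
Why: MnO2 oxidation of a benzylic/propargylic alcohol is neutral and should leave the silyl enol ether and the MOM ether alone.

**Step 9**
Reactants: 13 1-{3-[1-(tert-butyldimethylsilyloxy)vinyl]-6-(methoxymethoxy)-2-methyl-4-(3-methylbutyl)phenyl}prop-2-yn-1-one; 14 1-(2,4,6-triisopropylphenyl)ethanol (enantiomer chosen for the (3R) product of step 10)
Product: 15 (E)-1-{3-[1-(tert-butyldimethylsilyloxy)vinyl]-6-(methoxymethoxy)-2-methyl-4-(3-methylbutyl)phenyl}-3-[1-(2,4,6-triisopropylphenyl)ethoxy]prop-2-en-1-one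
Conditions: PMe3 (10 mol%), CH2Cl2, 0 °C to rt
Reagents that add atoms: none
Why: Phosphine-catalysed conjugate addition of an alcohol to a terminal ynone (oxa-Michael addition) gives the (E)-β-alkoxy enone, and the auxiliary keeps its configuration because its C–O bond is not broken.

**Step 10**
Reactants: 15 (E)-1-{3-[1-(tert-butyldimethylsilyloxy)vinyl]-6-(methoxymethoxy)-2-methyl-4-(3-methylbutyl)phenyl}-3-[1-(2,4,6-triisopropylphenyl)ethoxy]prop-2-en-1-one
Product: 18 (3R)-5-[1-(tert-butyldimethylsilyloxy)vinyl]-8-(methoxymethoxy)-6-(3-methylbutyl)-3-[1-(2,4,6-triisopropylphenyl)ethoxy]-3,4-dihydronaphthalen-1(2H)-one, via photoenol 16 (not isolated), via tetralone enol 17 (not isolated)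
Conditions: hν (365 nm LED), degassed PhMe (5 mM), 10 °C; then Et3N-treated SiO2
Reagents that add atoms: none
Why: Proposed new method: the excited aryl ketone takes a hydrogen from the ortho C-methyl group (the future C4) through a six-membered transition state and gives the (E)-dienol 16, a hydroxy-o-quinodimethane in which C4=C4a–C8a=C1–C2=C3 is a 1,3,5-hexatriene, and this closes thermally to the C4–C3 bond with return of the benzene ring before enol 17 ketonizes to 18. The closest known reaction types are the photoenolization/Diels–Alder reaction of o-tolyl aldehydes and ketones, where the same kind of dienol is trapped by an outside alkene, and the thermal ring opening of 1-alkenylbenzocyclobutenols, whose dienols close in the same 6π manner to 1-tetralones. Ring B, the only ring closed, forms by a thermal disrotatory 6π-electrocyclization in which all six ring carbons are the triene carbons. The only new stereocenter, C3, is controlled by the 1-arylethyl group on the enol ether oxygen: with the O–C3 bond s-cis and the carbinol C–H in the enone plane the Trip group covers one face of C2=C3, C4 bonds to the other and, with the auxiliary enantiomer chosen for the required face, (3R) should result, while the (3S) epimer, a diastereomer, should be removable by chromatography. The step needs hydrogen transfer from the C-methyl group and not from the OCH2 of the MOM ether (six- against seven-membered transition state), the dienol geometry with the vinyl group on the side of C4 (the outward hydroxyl is held by a hydrogen bond to the MOM oxygen on C8, the inward isomer only falls back to the ketone) and the alkoxy group outside the closing ring, which the (E)-enol ether provides. Light of 365 nm should be absorbed by the aroyl enone only, since the substrate carries the future pyranone carbons as a transparent silyl enol ether.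

**Step 11**
Reactants: 18 (3R)-5-[1-(tert-butyldimethylsilyloxy)vinyl]-8-(methoxymethoxy)-6-(3-methylbutyl)-3-[1-(2,4,6-triisopropylphenyl)ethoxy]-3,4-dihydronaphthalen-1(2H)-one; 19 malonyl dichloride
Product: 21 (3R)-5-(4-hydroxy-2-oxo-2H-pyran-6-yl)-8-(methoxymethoxy)-6-(3-methylbutyl)-3-[1-(2,4,6-triisopropylphenyl)ethoxy]-3,4-dihydronaphthalen-1(2H)-one, via keto acid chloride 20 (not isolated)
Conditions: 2,6-di-tert-butyl-4-methylpyridine, Et2O, −78 to 0 °C
Reagents that add atoms: none
Why: C-acylation of the silyl enol ether by malonyl dichloride followed by closure of the 1,3-diketone enol onto the second acid chloride is the known 4-hydroxy-2-pyranone synthesis from silyl enol ethers, and the hindered pyridine takes up HCl so that the ethers and the β-alkoxy ketone should survive.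

**Step 12**
Reactants: 21 (3R)-5-(4-hydroxy-2-oxo-2H-pyran-6-yl)-8-(methoxymethoxy)-6-(3-methylbutyl)-3-[1-(2,4,6-triisopropylphenyl)ethoxy]-3,4-dihydronaphthalen-1(2H)-one
Product: 22 (3R)-3,8-dihydroxy-5-(4-hydroxy-2-oxo-2H-pyran-6-yl)-6-(3-methylbutyl)-3,4-dihydronaphthalen-1(2H)-one
Conditions: TFA/CH2Cl2/H2O, 0 °C
Reagents that add atoms: none
Why: Acidolysis cleaves the MOM acetal and ionizes the benzylic ether on the auxiliary side (SN1 at the 1-arylethyl carbon), so the C3–O bond is never broken and the (R) configuration is kept.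

**Compound list**

1 | 2,4-dihydroxy-6-methylbenzaldehyde | O=Cc1c(C)cc(O)cc1O | starting material
2 | 4-formyl-3-hydroxy-5-methylphenyl trifluoromethanesulfonate | O=Cc1c(C)cc(OS(=O)(=O)C(F)(F)F)cc1O | intermediate
3 | 4-formyl-3-(methoxymethoxy)-5-methylphenyl trifluoromethanesulfonate | O=Cc1c(C)cc(OS(=O)(=O)C(F)(F)F)cc1OCOC | intermediate
4 | (3-methylbutyl)zinc bromide | CC(C)CC[Zn]Br | starting material
5 | 2-(methoxymethoxy)-6-methyl-4-(3-methylbutyl)benzaldehyde | O=Cc1c(C)cc(CCC(C)C)cc1OCOC | intermediate
6 | 3-bromo-6-(methoxymethoxy)-2-methyl-4-(3-methylbutyl)benzaldehyde | O=Cc1c(C)c(Br)c(CCC(C)C)cc1OCOC | intermediate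
7 | tributyl(1-ethoxyvinyl)stannane | CCCC[Sn](CCCC)(CCCC)C(=C)OCC | starting material
8 | 3-(1-ethoxyvinyl)-6-(methoxymethoxy)-2-methyl-4-(3-methylbutyl)benzaldehyde | O=Cc1c(C)c(C(=C)OCC)c(CCC(C)C)cc1OCOC | intermediate
9 | 3-acetyl-6-(methoxymethoxy)-2-methyl-4-(3-methylbutyl)benzaldehyde | O=Cc1c(C)c(C(C)=O)c(CCC(C)C)cc1OCOC | intermediate
10 | 3-[1-(tert-butyldimethylsilyloxy)vinyl]-6-(methoxymethoxy)-2-methyl-4-(3-methylbutyl)benzaldehyde | O=Cc1c(C)c(C(=C)O[Si](C)(C)C(C)(C)C)c(CCC(C)C)cc1OCOC | intermediate
11 | ethynylmagnesium bromide | C#C[Mg]Br | starting material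
12 | racemic 1-{3-[1-(tert-butyldimethylsilyloxy)vinyl]-6-(methoxymethoxy)-2-methyl-4-(3-methylbutyl)phenyl}prop-2-yn-1-ol | C#CC(O)c1c(C)c(C(=C)O[Si](C)(C)C(C)(C)C)c(CCC(C)C)cc1OCOC | intermediate
13 | 1-{3-[1-(tert-butyldimethylsilyloxy)vinyl]-6-(methoxymethoxy)-2-methyl-4-(3-methylbutyl)phenyl}prop-2-yn-1-one | C#CC(=O)c1c(C)c(C(=C)O[Si](C)(C)C(C)(C)C)c(CCC(C)C)cc1OCOC | intermediate
14 | 1-(2,4,6-triisopropylphenyl)ethanol (one enantiomer; the structures do not show the hand of this auxiliary, free or bound) | CC(O)c1c(C(C)C)cc(C(C)C)cc1C(C)C | starting material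
15 | (E)-1-{3-[1-(tert-butyldimethylsilyloxy)vinyl]-6-(methoxymethoxy)-2-methyl-4-(3-methylbutyl)phenyl}-3-[1-(2,4,6-triisopropylphenyl)ethoxy]prop-2-en-1-one | O=C(/C=C/OC(C)c1c(C(C)C)cc(C(C)C)cc1C(C)C)c1c(C)c(C(=C)O[Si](C)(C)C(C)(C)C)c(CCC(C)C)cc1OCOC | intermediate
16 | photoenol of 15: (E)-1-{3-[1-(tert-butyldimethylsilyloxy)vinyl]-6-(methoxymethoxy)-2-methylene-4-(3-methylbutyl)cyclohexa-3,5-dien-1-ylidene}-3-[1-(2,4,6-triisopropylphenyl)ethoxy]prop-2-en-1-ol, hydroxyl on the side of the MOM-bearing carbon, alkoxyvinyl group on the side of the exocyclic methylene | C=C1/C(=C(/O)\C=C\OC(C)c2c(C(C)C)cc(C(C)C)cc2C(C)C)C(OCOC)=CC(CCC(C)C)=C1C(=C)O[Si](C)(C)C(C)(C)C | intermediate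
17 | (3R)-5-[1-(tert-butyldimethylsilyloxy)vinyl]-8-(methoxymethoxy)-6-(3-methylbutyl)-3-[1-(2,4,6-triisopropylphenyl)ethoxy]-3,4-dihydronaphthalen-1-ol (enol of 18) | OC1=C[C@H](OC(C)c3c(C(C)C)cc(C(C)C)cc3C(C)C)Cc2c1c(OCOC)cc(CCC(C)C)c2C(=C)O[Si](C)(C)C(C)(C)C | intermediate
18 | (3R)-5-[1-(tert-butyldimethylsilyloxy)vinyl]-8-(methoxymethoxy)-6-(3-methylbutyl)-3-[1-(2,4,6-triisopropylphenyl)ethoxy]-3,4-dihydronaphthalen-1(2H)-one | O=C1C[C@H](OC(C)c3c(C(C)C)cc(C(C)C)cc3C(C)C)Cc2c1c(OCOC)cc(CCC(C)C)c2C(=C)O[Si](C)(C)C(C)(C)C | intermediate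
19 | malonyl dichloride | O=C(Cl)CC(Cl)=O | starting material
20 | 5-{(7R)-4-(methoxymethoxy)-2-(3-methylbutyl)-5-oxo-7-[1-(2,4,6-triisopropylphenyl)ethoxy]-5,6,7,8-tetrahydronaphthalen-1-yl}-3,5-dioxopentanoyl chloride | O=C1C[C@H](OC(C)c3c(C(C)C)cc(C(C)C)cc3C(C)C)Cc2c1c(OCOC)cc(CCC(C)C)c2C(=O)CC(=O)CC(Cl)=O | intermediate
21 | (3R)-5-(4-hydroxy-2-oxo-2H-pyran-6-yl)-8-(methoxymethoxy)-6-(3-methylbutyl)-3-[1-(2,4,6-triisopropylphenyl)ethoxy]-3,4-dihydronaphthalen-1(2H)-one | O=C1C[C@H](OC(C)c3c(C(C)C)cc(C(C)C)cc3C(C)C)Cc2c1c(OCOC)cc(CCC(C)C)c2-c1cc(O)cc(=O)o1 | intermediate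
22 | (3R)-3,8-dihydroxy-5-(4-hydroxy-2-oxo-2H-pyran-6-yl)-6-(3-methylbutyl)-3,4-dihydronaphthalen-1(2H)-one | CC(C)CCc1cc(O)c2c(c1-c1cc(O)cc(=O)o1)C[C@@H](O)CC2=O | target

**Step count and risks**

Total steps: 12. Longest linear sequence: 12 steps (from 1 to 22).

Steps most likely to fail:

1. Step 10. The excited enone may lose its energy by E/Z isomerization of the C2=C3 bond, or the dienol may fall back to the ketone faster than it cyclizes. Hydrogen transfer from the OCH2 of the MOM ether, further photoreaction of the tetralone product, and weak facial discrimination by the auxiliary are further ways to lose material or selectivity. The fallback gives up light and the neutral pericyclic sequence and makes the same bond from a preformed benzylic carbanion, using known reaction types (lateral lithiation of an o-tolyl ketone that has no α-hydrogen, intramolecular Michael addition to a β-alkoxy enone, kinetic protonation). It sets out from enone 15 (auxiliary enantiomer as required for the (3R) product), which is treated with lithium 2,2,6,6-tetramethylpiperidide (LiTMP) in THF at −78 °C. Deprotonation of the C-methyl group gives the o-quinodimethane lithium dienolate F1, which closes onto C3 to the tetralone lithium enolate F2. Acetic acid at −78 °C, added before the enolate can expel the β-alkoxide, brings the route back at 18.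

2. Step 11. Hydrogen chloride or the twofold acid chloride may cleave the acid-labile benzylic and MOM ethers, acylate the hydroxyl groups so freed, or drive β-elimination of the C3 alkoxy group towards a naphthol. The fallback builds ring C in two neutral stages and sets out from 18. Lewis-acid-catalysed C-acylation of the silyl enol ether (Mukaiyama-type; tert-butyl 3-chloro-3-oxopropanoate, ZnCl2 10 mol%, CH2Cl2, 0 °C) gives the tert-butyl 3,5-dioxopentanoate F3. Heating F3 in toluene at 110 °C expels tert-butanol to give the acylketene F4, which lactonizes onto the enolized aryl ketone and brings the route back at 21.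

3. Step 9. The hindered secondary alcohol may add too slowly, so that the phosphonium enolate oligomerizes the terminal ynone instead. The fallback replaces the catalytic conjugate addition by a stoichiometric addition–elimination and sets out from ynone 13. Hydrochlorination (LiCl, AcOH, MeCN, 0 °C) gives the (Z)-β-chlorovinyl ketone F5. The sodium alkoxide F6, made from 14 with NaH in THF, displaces chloride at 0 °C and brings the route back at 15 as the (E)-isomer.

**Further compounds**

F1 | step 10 | o-quinodimethane lithium dienolate from lateral lithiation of 15 | [Li+].[O-]C(/C=C/OC(C)c1c(C(C)C)cc(C(C)C)cc1C(C)C)=C1C(=C)C(C(=C)O[Si](C)(C)C(C)(C)C)=C(CCC(C)C)C=C1OCOC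
F2 | step 10 | lithium enolate of 18 | [Li+].[O-]C1=C[C@H](OC(C)c3c(C(C)C)cc(C(C)C)cc3C(C)C)Cc2c1c(OCOC)cc(CCC(C)C)c2C(=C)O[Si](C)(C)C(C)(C)C
F3 | step 11 | tert-butyl 5-{(7R)-4-(methoxymethoxy)-2-(3-methylbutyl)-5-oxo-7-[1-(2,4,6-triisopropylphenyl)ethoxy]-5,6,7,8-tetrahydronaphthalen-1-yl}-3,5-dioxopentanoate | O=C1C[C@H](OC(C)c3c(C(C)C)cc(C(C)C)cc3C(C)C)Cc2c1c(OCOC)cc(CCC(C)C)c2C(=O)CC(=O)CC(=O)OC(C)(C)C
F4 | step 11 | acylketene from F3 (5-aryl-3,5-dioxopent-1-en-1-one) | O=C1C[C@H](OC(C)c3c(C(C)C)cc(C(C)C)cc3C(C)C)Cc2c1c(OCOC)cc(CCC(C)C)c2C(=O)CC(=O)C=C=O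
F5 | step 9 | (Z)-3-chloro-1-{3-[1-(tert-butyldimethylsilyloxy)vinyl]-6-(methoxymethoxy)-2-methyl-4-(3-methylbutyl)phenyl}prop-2-en-1-one | O=C(/C=C\Cl)c1c(C)c(C(=C)O[Si](C)(C)C(C)(C)C)c(CCC(C)C)cc1OCOC
F6 | step 9 | sodium 1-(2,4,6-triisopropylphenyl)ethoxide | [Na+].[O-]C(C)c1c(C(C)C)cc(C(C)C)cc1C(C)C
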